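The key step exploits the aldol-type relationship hidden in the oxolane ring: O1–C2(aryl) lies β to the C3 hydroxymethyl carbon, so C2 is a masked acetal carbon and C3–CH2OH a masked enol ether. Both are held in a seven-membered 4,5-dihydro-1,3-dioxepine (cyclic vinyl acetal). A Lewis acid-triggered [1,3] O-to-C shift contracts this ring to the oxolane in one operation: it forms C2–C3, extrudes one ring oxygen and one ring carbon as the C3 formyl group, and relays the single stereocentre of the precursor (the future benzyl-bearing C4) to C2 and C3. The precursor arises by asymmetric benzylic Heck reaction on the veratraldehyde acetal of cis-2-butene-1,4-diol.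

Key step: step 5

Remark (assumption): the sense of induction of the chiral ligand in step 4 cannot be assigned in advance for this olefin; the ligand antipode that delivers (5R)-7 is the one meant. Both C2 epimers of 7 are carried on together, because C2 becomes planar in step 5.

Step 1
Reactants: 1 4-formyl-2-methoxyphenyl acetate (vanillin acetate)
Product: 2 4-(hydroxymethyl)-2-methoxyphenyl acetate
Conditions: NaBH4 (0.5 equiv), THF–MeOH 10:1, 0 °C, short contact; aq. NH4Cl
Reagents that add atoms: none
Why: Chemoselective borohydride reduction of the aldehyde, which is much faster than attack on the aryl acetate; substoichiometric hydride, low temperature and a buffered quench should suppress acetyl migration and transesterification.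

Step 2
Reactants: 2 4-(hydroxymethyl)-2-methoxyphenyl acetate
Product: 3 [4-(acetyloxy)-3-methoxyphenyl]methyl trifluoroacetate
Conditions: (CF3CO)2O, pyridine, CH2Cl2, 0 °C; non-aqueous work-up, used directly
Reagents that add atoms: trifluoroacetic anhydride, O=C(OC(=O)C(F)(F)F)C(F)(F)F
Why: O-acylation of the primary benzylic alcohol; the para-acetoxy group makes the benzylic trifluoroacetate far less prone to spontaneous ionisation than a para-alkoxy analogue, so it should be isolable.

Step 3
Reactants: 4 (Z)-but-2-ene-1,4-diol; 5 3,4-dimethoxybenzaldehyde (veratraldehyde)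
Product: 6 2-(3,4-dimethoxyphenyl)-4,7-dihydro-1,3-dioxepine
Conditions: p-TsOH·H2O (cat.), cyclohexane, reflux, Dean–Stark
Reagents that add atoms: none
Why: Acid-catalysed acetalisation with azeotropic removal of water; the Z-olefin holds the two hydroxyls in place for closure of the seven-membered cyclic acetal, which is achiral (mirror plane through C2).

Step 4
Reactants: 6 2-(3,4-dimethoxyphenyl)-4,7-dihydro-1,3-dioxepine (2 equiv); 3 [4-(acetyloxy)-3-methoxyphenyl]methyl trifluoroacetate
Product: 7 (5R)-5-{[4-(acetyloxy)-3-methoxyphenyl]methyl}-2-(3,4-dimethoxyphenyl)-4,5-dihydro-1,3-dioxepine (both C2 epimers)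
Conditions: Pd(dba)2 (5 mol %), BINOL-derived phosphoramidite, e.g. the unlike (axis versus both amine centres) diastereomer of binaphthyl N,N-bis(1-phenylethyl)phosphoramidite (12 mol %, whichever enantiomer leads to (5R)-7), Li2CO3, THF, 50 °C
Reagents that add atoms: none
Why: Asymmetric Mizoroki–Heck reaction of a benzylic electrophile with a cyclic cis-olefin: Pd(0) ionises the trifluoroacetate to a cationic η3-benzyl-Pd species, syn-carbopalladation of C5=C6 is followed by syn β-hydride elimination that can only go toward C7 (the C5–H is anti to Pd), so the double bond ends as the enol ether, and the chiral ligand distinguishes the enantiotopic olefin carbons and thereby sets C5 as R on either ring face.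

Step 5
Reactants: 7 (5R)-5-{[4-(acetyloxy)-3-methoxyphenyl]methyl}-2-(3,4-dimethoxyphenyl)-4,5-dihydro-1,3-dioxepine
Product: 9 (2S,3R,4R)-4-{[4-(acetyloxy)-3-methoxyphenyl]methyl}-2-(3,4-dimethoxyphenyl)oxolane-3-carbaldehyde, via ring-opened oxocarbenium silyl enol ether triflate 8 (not isolated)
Conditions: TMSOTf (10 mol %), CH2Cl2 (dilute), −78 °C; Et3N quench at −78 °C
Reagents that add atoms: none
Why: TMSOTf silylates the enol-ether oxygen O1 and ionises the C2–O1 bond to an (E)-veratryl oxocarbenium ion tethered through O3–C4–C5 to a (Z)-silyl enol ether, whose carbon C6 then attacks C2 (intramolecular Mukaiyama aldol/Prins-type addition), after which silyl transfer from the resulting O-silyl oxocarbenium to the next molecule of 7 releases the aldehyde and carries the chain. The closest known reaction type is the Lewis acid-mediated [1,3] O-to-C ring contraction of 4,5-dihydro-1,3-dioxepines (cyclic vinyl acetals) to tetrahydrofuran-3-carbaldehydes, a relative of the Petasis–Ferrier rearrangement. The oxolane closes in a 5-(enolexo)-endo-trig mode (O3=C2 inside the new ring, enol C6=C7 outside), so the seven-membered ring loses O1 and C7, which become the formyl group on C3. C4 of the product is the untouched C5 stereocentre of 7; C3 is set by attack on the enol face anti to the arylmethyl group in the A(1,3)-minimised conformer (C5–H eclipsing the Z-enol ether, tether and arylmethyl group on opposite faces), which should give 3,4-trans, and C2 by the cis topicity of (E)-oxocarbenium and (Z)-enol ether that this rearrangement shows kinetically at low temperature, which should give 2,3-cis and hence the required trans relation between the C2 aryl and C4 arylmethyl groups. The step needs kinetic control, because retro-aldol-type reopening would drain the material into the all-trans isomer; low temperature, catalytic acid and a cold amine quench are meant to secure it, and ionisation of the other acetal bond (C2–O3) is unproductive and reversible. Both C2 epimers of 7 converge because C2 is planar in the oxocarbenium ion.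

Step 6
Reactants: 9 (2S,3R,4R)-4-{[4-(acetyloxy)-3-methoxyphenyl]methyl}-2-(3,4-dimethoxyphenyl)oxolane-3-carbaldehyde
Product: 11 [(2S,3R,4R)-2-(3,4-dimethoxyphenyl)-4-[(4-hydroxy-3-methoxyphenyl)methyl]oxolan-3-yl]methanol, via (2S,3S,4R)-2-(3,4-dimethoxyphenyl)-4-[(4-hydroxy-3-methoxyphenyl)methyl]oxolane-3-carbaldehyde 10 (not isolated)
Conditions: K2CO3 (1.5 equiv), MeOH, 0 °C to rt until the C3 epimer ratio is constant; then NaBH4, 0 °C; aq. NH4Cl
Reagents that add atoms: none
Why: Base-mediated methanolysis of the aryl acetate and thermodynamic epimerisation of the enolisable C3 should move the formyl group trans to the directly attached C2 aryl group (2,3-trans, 3,4-cis), ring opening by β-alkoxide elimination being stereoelectronically disfavoured in the oxolane (reverse of a 5-endo-trig closure), and borohydride reduction of the aldehyde then fixes C3 without touching any stereocentre.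

Compound list
1 | 4-formyl-2-methoxyphenyl acetate (vanillin acetate) | CC(=O)Oc1ccc(C=O)cc1OC | starting material
2 | 4-(hydroxymethyl)-2-methoxyphenyl acetate | CC(=O)Oc1ccc(CO)cc1OC | intermediate
3 | [4-(acetyloxy)-3-methoxyphenyl]methyl trifluoroacetate | CC(=O)Oc1ccc(COC(=O)C(F)(F)F)cc1OC | intermediate
4 | (Z)-but-2-ene-1,4-diol | OC/C=C\CO | starting material
5 | 3,4-dimethoxybenzaldehyde (veratraldehyde) | COc1ccc(C=O)cc1OC | starting material
6 | 2-(3,4-dimethoxyphenyl)-4,7-dihydro-1,3-dioxepine | COc1ccc(cc1OC)C1OCC=CCO1 | intermediate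
7 | (5R)-5-{[4-(acetyloxy)-3-methoxyphenyl]methyl}-2-(3,4-dimethoxyphenyl)-4,5-dihydro-1,3-dioxepine (both C2 epimers) | COc1cc(C[C@H]2COC(c3ccc(OC)c(OC)c3)OC=C2)ccc1OC(C)=O | intermediate
8 | (R)-configured ring-opened ion pair: (E)-3,4-dimethoxybenzylidene oxocarbenium linked through O–CH2–CH(arylmethyl) to a (Z)-trimethylsilyl enol ether, triflate counter-ion (not isolated) | COc1cc(C[C@@H](C[O+]=Cc2ccc(OC)c(OC)c2)/C=C\O[Si](C)(C)C)ccc1OC(C)=O.[O-]S(=O)(=O)C(F)(F)F | intermediate
9 | (2S,3R,4R)-4-{[4-(acetyloxy)-3-methoxyphenyl]methyl}-2-(3,4-dimethoxyphenyl)oxolane-3-carbaldehyde (2,3-cis, 3,4-trans) | COc1cc(C[C@H]2CO[C@H](c3ccc(OC)c(OC)c3)[C@@H]2C=O)ccc1OC(C)=O | intermediate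
10 | (2S,3S,4R)-2-(3,4-dimethoxyphenyl)-4-[(4-hydroxy-3-methoxyphenyl)methyl]oxolane-3-carbaldehyde (2,3-trans, 3,4-cis; not isolated) | COc1cc(C[C@H]2CO[C@H](c3ccc(OC)c(OC)c3)[C@H]2C=O)ccc1O | intermediate
11 | [(2S,3R,4R)-2-(3,4-dimethoxyphenyl)-4-[(4-hydroxy-3-methoxyphenyl)methyl]oxolan-3-yl]methanol | COc1cc(C[C@H]2CO[C@H](c3ccc(OC)c(OC)c3)[C@H]2CO)ccc1O | target

Total step count: 6
Longest linear sequence: 5 steps (steps 1, 2, 4, 5, 6; 1 → 2 → 3 → 7 → 9 → 11)

Steps most likely to fail

Step 4 (asymmetric benzylic Heck reaction). What may go wrong: weak enantiotopic discrimination at a remote, nearly symmetrical olefin, sluggish insertion of the η3-benzyl-Pd species, and acid-induced loss of the vinyl acetal as it forms. The fallback sets out from 2 (together with 5) and comes back at 7; it sets the stereocentre by asymmetric double-bond migration instead of C–C bond formation. Alcohol 2 is converted with PBr3 (Et2O, 0 °C) into 4-(bromomethyl)-2-methoxyphenyl acetate F1. Palladium-catalysed syn-hydrostannation of 2-butyne-1,4-diol (Bu3SnH, PdCl2(PPh3)2 cat., THF) should give (E)-2-(tributylstannyl)but-2-ene-1,4-diol F2. Stille coupling of F1 with F2 (Pd2(dba)3, AsPh3, THF, 60 °C) should give (Z)-2-{[4-(acetyloxy)-3-methoxyphenyl]methyl}but-2-ene-1,4-diol F3. Acetalisation of F3 with 5 (PPTS, benzene, Dean–Stark) should give racemic 5-{[4-(acetyloxy)-3-methoxyphenyl]methyl}-2-(3,4-dimethoxyphenyl)-4,7-dihydro-1,3-dioxepine F4. Nickel hydride-catalysed asymmetric olefin isomerisation (NiBr2[Me-DuPhos] cat., LiBHEt3 cat., THF, −40 °C, ligand antipode chosen for 5R) is then expected to deliver hydride to the substituted carbon C5 with enantioface control and to eliminate toward C7, moving the double bond into the enol ether position and giving 7.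

Step 5 (ring contraction). What may go wrong: reversible C2–C3 bond formation through the very stable veratryl oxocarbenium ion, which erodes the kinetic facial selectivity and drains the 2,4-trans product into the all-trans isomer; also hydrolysis or oligomerisation of the vinyl acetal. The fallback sets out from 7 and comes back at 11; it builds the same stereotriad by lactone alkylation and cyclodehydration instead of rearrangement. Mild hydrolysis of 7 (AcOH–THF–H2O, rt) should release 5 and give (4R)-4-{[4-(acetyloxy)-3-methoxyphenyl]methyl}oxolan-2-ol F5. Oxidation (TEMPO cat., PhI(OAc)2, CH2Cl2) gives (4R)-4-{[4-(acetyloxy)-3-methoxyphenyl]methyl}oxolan-2-one F6. Pyrrolidine (CH2Cl2, 0 °C) removes the aryl acetate to give (4R)-4-[(4-hydroxy-3-methoxyphenyl)methyl]oxolan-2-one F7. The dianion of F7 (LDA, 2.2 equiv, THF, −78 °C) should add to 5 anti to the arylmethyl group to give (3S,4R)-3-[(3,4-dimethoxyphenyl)(hydroxy)methyl]-4-[(4-hydroxy-3-methoxyphenyl)methyl]oxolan-2-one F8 as carbinol epimers. LiAlH4 (THF, 0 °C) gives (2R,3R)-2-[(3,4-dimethoxyphenyl)(hydroxy)methyl]-3-[(4-hydroxy-3-methoxyphenyl)methyl]butane-1,4-diol F9. Catalytic camphorsulfonic acid (CH2Cl2, 0 °C) should ionise the benzylic carbinol; capture by the primary hydroxyl on the arylmethyl-bearing carbon closes the oxolane with C2 under thermodynamic control (aryl trans to the hydroxymethyl group), giving 11. The trans lactone becomes the 3,4-cis oxolane because the former lactone carbonyl carbon ends as the exocyclic hydroxymethyl group.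

Step 6 (epimerisation, deacetylation and reduction in one pot). What may go wrong: incomplete thermodynamic bias between the two C3 epimers (each has one cis-vicinal pair), base-induced self-condensation of the aldehyde, and reduction of aldehyde that has not yet epimerised. The fallback sets out from 9 and comes back at 11; it moves the C3 correction to the ester oxidation level, where the epimers tolerate prolonged equilibration, can be separated and the unwanted one resubmitted before an irreversible reduction. Pinnick oxidation of 9 (NaClO2, NaH2PO4, 2-methyl-2-butene, t-BuOH–H2O) should give (2S,3R,4R)-4-{[4-(acetyloxy)-3-methoxyphenyl]methyl}-2-(3,4-dimethoxyphenyl)oxolane-3-carboxylic acid F10. Methylation (MeI, K2CO3, DMF) gives methyl (2S,3R,4R)-4-{[4-(acetyloxy)-3-methoxyphenyl]methyl}-2-(3,4-dimethoxyphenyl)oxolane-3-carboxylate F11. NaOMe in MeOH (rt to 50 °C; NH4Cl quench) should cleave the acetate and equilibrate C3 to methyl (2S,3S,4R)-2-(3,4-dimethoxyphenyl)-4-[(4-hydroxy-3-methoxyphenyl)methyl]oxolane-3-carboxylate F12. LiAlH4 (THF, 0 °C) reduces F12 to 11.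

Further compounds
F1 | step 4 | 4-(bromomethyl)-2-methoxyphenyl acetate | CC(=O)Oc1ccc(CBr)cc1OC
F2 | step 4 | (E)-2-(tributylstannyl)but-2-ene-1,4-diol | CCCC[Sn](CCCC)(CCCC)/C(CO)=C/CO
F3 | step 4 | (Z)-2-{[4-(acetyloxy)-3-methoxyphenyl]methyl}but-2-ene-1,4-diol | CC(=O)Oc1ccc(C/C(CO)=C/CO)cc1OC
F4 | step 4 | rac-5-{[4-(acetyloxy)-3-methoxyphenyl]methyl}-2-(3,4-dimethoxyphenyl)-4,7-dihydro-1,3-dioxepine | COc1ccc(cc1OC)C1OCC=C(Cc2ccc(OC(C)=O)c(OC)c2)CO1
F5 | step 5 | (4R)-4-{[4-(acetyloxy)-3-methoxyphenyl]methyl}oxolan-2-ol (anomer mixture) | CC(=O)Oc1ccc(C[C@@H]2CC(O)OC2)cc1OC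
F6 | step 5 | (4R)-4-{[4-(acetyloxy)-3-methoxyphenyl]methyl}oxolan-2-one | CC(=O)Oc1ccc(C[C@@H]2CC(=O)OC2)cc1OC
F7 | step 5 | (4R)-4-[(4-hydroxy-3-methoxyphenyl)methyl]oxolan-2-one | COc1cc(C[C@@H]2CC(=O)OC2)ccc1O
F8 | step 5 | (3S,4R)-3-[(3,4-dimethoxyphenyl)(hydroxy)methyl]-4-[(4-hydroxy-3-methoxyphenyl)methyl]oxolan-2-one (carbinol epimers) | COc1cc(C[C@H]2COC(=O)[C@@H]2C(O)c2ccc(OC)c(OC)c2)ccc1O
F9 | step 5 | (2R,3R)-2-[(3,4-dimethoxyphenyl)(hydroxy)methyl]-3-[(4-hydroxy-3-methoxyphenyl)methyl]butane-1,4-diol (carbinol epimers) | COc1cc(C[C@@H](CO)[C@H](CO)C(O)c2ccc(OC)c(OC)c2)ccc1O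
F10 | step 6 | (2S,3R,4R)-4-{[4-(acetyloxy)-3-methoxyphenyl]methyl}-2-(3,4-dimethoxyphenyl)oxolane-3-carboxylic acid | COc1cc(C[C@H]2CO[C@H](c3ccc(OC)c(OC)c3)[C@@H]2C(O)=O)ccc1OC(C)=O
F11 | step 6 | methyl (2S,3R,4R)-4-{[4-(acetyloxy)-3-methoxyphenyl]methyl}-2-(3,4-dimethoxyphenyl)oxolane-3-carboxylate | COc1cc(C[C@H]2CO[C@H](c3ccc(OC)c(OC)c3)[C@@H]2C(=O)OC)ccc1OC(C)=O
F12 | step 6 | methyl (2S,3S,4R)-2-(3,4-dimethoxyphenyl)-4-[(4-hydroxy-3-methoxyphenyl)methyl]oxolane-3-carboxylate | COc1cc(C[C@H]2CO[C@H](c3ccc(OC)c(OC)c3)[C@H]2C(=O)OC)ccc1O
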